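A direct plan would acylate a 2-hydroxyaryl enaminone to a 2-methyl-3-methoxalylchromone, methylenate it to the vinylchromone A1, close the cyclopentene carbinol A2 by a carbene-catalysed umpolung cyclisation, and add to A2 the 1-aryl-isobenzofuran A3 (from a phthalan acetal and acid) in a Diels–Alder reaction to reach the penta-MOM ether A4, which would be unmasked last.
Its weakest steps would be:
- the carbene-catalysed ring closure to A2: a 1,6-addition/5-exo aldol without precedent on a vinylchromone, and the only source of absolute configuration;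
- the isobenzofuran cycloaddition: orientation, facial and exo selectivity (four stereocentres) would rest on one hydrogen bond and on reversibility, in hot acid that also meets the tertiary carbinol of A2;
- the fivefold MOM cleavage of A4 with a boron bromide: on the most precious material, whose doubly benzylic bridging ether between two ortho-oxygenated rings ionises and aromatises easily, next to a tertiary acetate.
It would also spend five steps on one pentasubstituted benzene and carry six MOM ethers.

Plan of the new route
Labels: C1 = C(OH)CO2Me; Ca, Cb = the cyclopentane CH carbons (Ca next to C1, Cb next to chromone C2); Cc (H) and Cq (aryl) = bridgeheads; rings A/B chromone, C cyclopentane, D oxygen bridge, E its benzo ring, F dihydroxyphenyl.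
Cut 1: Cb–C2(chromone) and Ca–C1, back to the strained alkene of a 1-aryl-7-oxabenzonorbornadiene and a 3-methoxalylchromone with free C2–H. Cut 2: the two aryl–bridgehead bonds, back to a 2-arylfuran and a 3,6-dioxygenated aryne held together by a silicon tether.
Order of rings: A/B and F with the furan are made apart; D and E appear together in the aryne–furan cycloaddition (the furan oxygen becomes the bridge); ring C closes last.
Enabling feature: ring C is at once the exo,cis-fused face of an oxanorbornene and, on the chromone, a C2–H next to the C3 keto ester, an ortho C–H/ketone pair that can add as a three-carbon unit across a strained alkene.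
The weak steps do not arise: C1 is created in the ring-C annulation (no carbene umpolung); exo fusion is dictated by the bicyclic alkene already in place (no isobenzofuran, no acid); only silicon groups are removed at the end, with buffered fluoride, and the chromone half is coupled unprotected.

Key step: step 14

Remark on the chemistry: the aryne cycloaddition gives a racemate, so the absolute configuration enters by resolution directly after it and would be assigned by correlation with the final product; the SMILES strings give the configuration of every compound.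

Step 1
Reactants: 1 5-chloro-2-methylphenol
Product: 2 4-bromo-5-chloro-2-methylphenol
Conditions: NBS, MeCN, 0 °C → rt
Reagents that add atoms: N-bromosuccinimide, O=C1CCC(=O)N1Br
Why: Electrophilic aromatic bromination should go para to the phenol, since one ortho position carries the methyl group and the other is crowded by chlorine; no stereocentre.

Step 2
Reactants: 2 4-bromo-5-chloro-2-methylphenol, 3 3-methylbutane-1,3-diol
Product: 4 4-(4-bromo-5-chloro-2-methylphenoxy)-2-methylbutan-2-ol
Conditions: PPh3, DIAD, THF, 0 °C → rt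
Reagents that add atoms: none
Why: Mitsunobu etherification should join the phenol to the primary hydroxyl only, because the tertiary alcohol is inert.

Step 3
Reactants: 4 4-(4-bromo-5-chloro-2-methylphenoxy)-2-methylbutan-2-ol
Product: 5 2-chloro-4-(3-hydroxy-3-methylbutoxy)-5-methylphenol
Conditions: CuI (10 mol %), 1,10-phenanthroline, KOH, DMSO/H2O, 100 °C, Ar
Reagents that add atoms: potassium hydroxide, [K+].[OH-]
Why: Copper-catalysed Ullmann-type hydroxylation should replace the bromide, which reacts far faster than the chloride kept as the later leaving group of the aryne.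

Step 4
Reactants: 6 2-bromobenzene-1,3-diol, 7 2-(furan-2-yl)-4,4,5,5-tetramethyl-1,3,2-dioxaborolane
Product: 8 2-(furan-2-yl)benzene-1,3-diol
Conditions: Pd(OAc)2 (3 mol %), SPhos, K3PO4, toluene/H2O, 80 °C
Reagents that add atoms: none
Why: Suzuki–Miyaura coupling with a dialkylbiarylphosphine should cope with the electron-rich, doubly ortho-substituted bromide and give the furan that will supply Cq, Cc and the bridging oxygen.

Step 5
Reactants: 5 2-chloro-4-(3-hydroxy-3-methylbutoxy)-5-methylphenol, 8 2-(furan-2-yl)benzene-1,3-diol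
Product: 11 4-{5-chloro-4-[({3-[(tert-butyldimethylsilyl)oxy]-2-(furan-2-yl)phenoxy}di(propan-2-yl)silyl)oxy]-2-methylphenoxy}-2-methylbutan-2-ol, via chlorosilane 9 (not isolated), via monophenol silane 10 (not isolated)
Conditions: i-Pr2SiCl2 (1.0 equiv), imidazole, CH2Cl2, −40 °C, slow addition of 5; then 8 (1.5 equiv), 0 °C → rt; then t-BuMe2SiCl, imidazole, rt
Reagents that add atoms: dichlorodi(propan-2-yl)silane, CC(C)[Si](Cl)(Cl)C(C)C; tert-butyl(chloro)dimethylsilane, CC(C)(C)[Si](C)(C)Cl
Why: Stepwise O-silylation should let the phenol of 5 (not its tertiary alcohol) and then one phenol of the symmetric diol 8 displace the two chlorides to give the mixed bis(aryloxy)silane that serves as a disposable tether, the remaining phenol being capped as its silyl ether; no stereocentre.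

Step 6
Reactants: 11 4-{5-chloro-4-[({3-[(tert-butyldimethylsilyl)oxy]-2-(furan-2-yl)phenoxy}di(propan-2-yl)silyl)oxy]-2-methylphenoxy}-2-methylbutan-2-ol
Product: 12 4-{5-chloro-4-[({3-[(tert-butyldimethylsilyl)oxy]-2-(furan-2-yl)phenoxy}di(propan-2-yl)silyl)oxy]-2-methylphenoxy}-2-methylbutan-2-yl acetate
Conditions: Ac2O, DMAP, Et3N, CH2Cl2, 40 °C
Reagents that add atoms: acetic anhydride, CC(=O)OC(C)=O
Why: DMAP-catalysed acylation should esterify the tertiary alcohol, which is now the only hydroxyl.

Step 7
Reactants: 12 4-{5-chloro-4-[({3-[(tert-butyldimethylsilyl)oxy]-2-(furan-2-yl)phenoxy}di(propan-2-yl)silyl)oxy]-2-methylphenoxy}-2-methylbutan-2-yl acetate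
Product: 15 racemic silicon-tethered 1-aryl-1,4-dihydro-1,4-epoxynaphthalene (oxabenzonorbornadiene) acetate, via dilithio chloroarene 13 (not isolated), via aryne 14 (not isolated)
Conditions: LiN(i-Pr)2 (2.6 equiv), THF (0.01 M), −78 → 0 °C; aq NH4Cl
Reagents that add atoms: none
Why: Intramolecular benzyne–furan Diels–Alder reaction through a disposable silicon tether: the amide base should remove the only ring proton flanked by chlorine and alkoxy oxygen (the tert-alkyl acetate waits as its stable lithium enolate, and lithium never sits ortho to the silyl ether, so no silyl shift), loss of LiCl gives the aryne, and the eight-membered tether lets the aryl-bearing furan carbon reach only the aryne carbon next to the silyloxy group, which fixes the regiochemistry while both bridgeheads form together as a racemate.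

Step 8
Reactants: 15 racemic silicon-tethered 1-aryl-1,4-dihydro-1,4-epoxynaphthalene acetate
Product: 16 single enantiomer of 15 with the bridgehead configuration of the target
Conditions: preparative SFC, amylose tris(3,5-dimethylphenylcarbamate) phase, CO2/i-PrOH
Reagents that add atoms: none
Why: Resolution on a chiral stationary phase should separate the two enantiomers (the two bridgeheads are locked to one another by the bicycle), and taking on the one shown fixes the absolute configuration of every later centre.

Step 9
Reactants: 17 3,5-dihydroxybenzyl alcohol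
Product: 18 1,3-bis(methoxymethoxy)-5-[(methoxymethoxy)methyl]benzene
Conditions: MOMCl (3.6 equiv), i-Pr2NEt, CH2Cl2, 0 °C → rt
Reagents that add atoms: chloromethyl methyl ether, COCCl
Why: Base-mediated O-alkylation (MOM acetal formation) of both phenols and the primary alcohol should also install the directing groups for the lithiation.

Step 10
Reactants: 18 1,3-bis(methoxymethoxy)-5-[(methoxymethoxy)methyl]benzene
Product: 21 1-[2-hydroxy-6-(methoxymethoxy)-4-[(methoxymethoxy)methyl]phenyl]ethan-1-one, via aryllithium 19 (not isolated), via tris-MOM ketone 20 (not isolated)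
Conditions: n-BuLi, TMEDA, THF, 0 °C; AcN(OMe)Me, −78 °C → rt; then 1 M HCl, MeOH, rt
Reagents that add atoms: N-methoxy-N-methylacetamide, CC(=O)N(C)OC
Why: Directed ortho-metalation should remove the proton between the two OMOM groups, Weinreb acylation stops at the ketone, and acid methanolysis cleaves only one MOM ether because the freed phenol is then locked to the carbonyl by a hydrogen bond.

Step 11
Reactants: 21 1-[2-hydroxy-6-(methoxymethoxy)-4-[(methoxymethoxy)methyl]phenyl]ethan-1-one
Product: 22 (2E)-3-(dimethylamino)-1-[2-hydroxy-6-(methoxymethoxy)-4-[(methoxymethoxy)methyl]phenyl]prop-2-en-1-one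
Conditions: Me2NCH(OMe)2 (2 equiv), toluene, 90 °C
Reagents that add atoms: N,N-dimethylformamide dimethyl acetal, COC(OC)N(C)C
Why: Condensation of the methyl ketone with the amide acetal (enaminone formation) should give the E enaminone while the hydrogen-bonded phenol stays free.

Step 12
Reactants: 22 (2E)-3-(dimethylamino)-1-[2-hydroxy-6-(methoxymethoxy)-4-[(methoxymethoxy)methyl]phenyl]prop-2-en-1-one
Product: 23 methyl 2-[5-(methoxymethoxy)-7-[(methoxymethoxy)methyl]-4-oxo-4H-chromen-3-yl]-2-oxoacetate
Conditions: ClCOCO2Me, pyridine, CH2Cl2, 0 °C → rt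
Reagents that add atoms: methyl chlorooxoacetate, COC(=O)C(Cl)=O
Why: C-acylation of the enaminone α-carbon, attack of the phenol on the iminium carbon and loss of dimethylamine (enaminone chromone synthesis, the established route to 3-methoxalylchromones) should give the keto ester at C3 and leave C2 as the C–H that the key step needs.

Step 13
Reactants: 23 methyl 2-[5-(methoxymethoxy)-7-[(methoxymethoxy)methyl]-4-oxo-4H-chromen-3-yl]-2-oxoacetate
Product: 24 methyl 2-[5-hydroxy-7-(hydroxymethyl)-4-oxo-4H-chromen-3-yl]-2-oxoacetate
Conditions: 3 M aq HCl, THF, 45 °C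
Reagents that add atoms: none
Why: Acid hydrolysis of both MOM acetals is done here, on a small and robust chromone, so that no acid is needed once the bridged core exists.

Step 14
Reactants: 16 single enantiomer of the silicon-tethered oxabenzonorbornadiene acetate, 24 methyl 2-[5-hydroxy-7-(hydroxymethyl)-4-oxo-4H-chromen-3-yl]-2-oxoacetate
Product: 25 bis-silyl ether of aspergichromone B (Si(i-Pr)2 bridge between the ring E phenol oxygen and one ring F oxygen; other ring F oxygen as tert-butyldimethylsilyl ether)
Conditions: [RhCl2(C5Me5)]2 (4 mol %), AgSbF6 (16 mol %), NaOAc (50 mol %), ClCH2CH2Cl, 60 °C; 24 (1.2 equiv)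
Reagents that add atoms: none
Why: Proposed new method: acetate-assisted rhodation of the acidic chromone C2–H, directed by the ketone oxygen of the 3-keto ester, should give a five-membered rhodacycle, the strained alkene of 16 then inserts into the Rh–C2 bond from its exo face (syn addition), and the alkylrhodium, held by the bridging oxygen, adds to the coordinated keto carbonyl before acetic acid releases the tertiary rhodium alkoxide. The closest known chemistry is the ketone- or amide-directed C–H activation/[3+2] carbocyclisation of arenes with alkynes (indenols) and with 7-oxabenzonorbornadienes under cyclopentadienyl complexes of trivalent rhodium or cobalt; new here are the chromone C2–H bond, the α-keto ester as directing electrophile and the aryl-substituted bridgehead. Ring C closes as a formal [3+2] in which the second bond forms by 5-exo-trig addition of C–Rh to C=O. Ca and Cb follow from syn exo addition to the bicyclic alkene (hydrogens endo, ring C cis and exo) relative to the resolved bridgeheads, and C1 follows from the rhodium that carries the carbonyl oxygen sitting on the bridge side, chelated by the epoxide oxygen, so that OH ends syn to the bridge and CO2Me anti. The step needs chromone C2 to bond to Cb, next to the aryl-bearing bridgehead: (C5Me5)Rh, the bulky end of the adding Rh–C bond, takes the open side next to Cc where the bridging oxygen can bind it, the flat C2–O1 edge of the chromone passes the tethered ring F and its silyl ether, and the opposite orientation would have to join the quaternary C1 to the carbon beside the quaternary Cq. Opening of the bridge by β-oxygen elimination should be outrun by the intramolecular addition to the very electrophilic keto ester.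

Step 15
Reactants: 25 bis-silyl ether of aspergichromone B
Product: 26 aspergichromone B
Conditions: Et3N·3HF (10 equiv), THF, 0 °C → rt
Reagents that add atoms: none
Why: Fluoride should cleave the three aryl Si–O bonds (silylene tether and silyl ether) under near-neutral conditions that leave the tertiary acetate, the methyl ester and the benzylic bridging ether untouched, so no stereocentre is affected.

Compound list
1 | 5-chloro-2-methylphenol | Cc1ccc(Cl)cc1O | starting material
2 | 4-bromo-5-chloro-2-methylphenol | Cc1cc(Br)c(Cl)cc1O | intermediate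
3 | 3-methylbutane-1,3-diol | CC(C)(O)CCO | starting material
4 | 4-(4-bromo-5-chloro-2-methylphenoxy)-2-methylbutan-2-ol | Cc1cc(Br)c(Cl)cc1OCCC(C)(C)O | intermediate
5 | 2-chloro-4-(3-hydroxy-3-methylbutoxy)-5-methylphenol | Cc1cc(O)c(Cl)cc1OCCC(C)(C)O | intermediate
6 | 2-bromobenzene-1,3-diol | Oc1cccc(O)c1Br | starting material
7 | 2-(furan-2-yl)-4,4,5,5-tetramethyl-1,3,2-dioxaborolane | CC1(C)OB(c2ccco2)OC1(C)C | starting material
8 | 2-(furan-2-yl)benzene-1,3-diol | Oc1cccc(O)c1-c1ccco1 | intermediate
9 | chloro[2-chloro-4-(3-hydroxy-3-methylbutoxy)-5-methylphenoxy]di(propan-2-yl)silane (not isolated) | Cc1cc(O[Si](Cl)(C(C)C)C(C)C)c(Cl)cc1OCCC(C)(C)O | intermediate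
10 | 3-({[2-chloro-4-(3-hydroxy-3-methylbutoxy)-5-methylphenoxy]di(propan-2-yl)silyl}oxy)-2-(furan-2-yl)phenol (not isolated) | Cc1cc(O[Si](Oc2cccc(O)c2-c2ccco2)(C(C)C)C(C)C)c(Cl)cc1OCCC(C)(C)O | intermediate
11 | 4-{5-chloro-4-[({3-[(tert-butyldimethylsilyl)oxy]-2-(furan-2-yl)phenoxy}di(propan-2-yl)silyl)oxy]-2-methylphenoxy}-2-methylbutan-2-ol | Cc1cc(O[Si](Oc2cccc(O[Si](C)(C)C(C)(C)C)c2-c2ccco2)(C(C)C)C(C)C)c(Cl)cc1OCCC(C)(C)O | intermediate
12 | 4-{5-chloro-4-[({3-[(tert-butyldimethylsilyl)oxy]-2-(furan-2-yl)phenoxy}di(propan-2-yl)silyl)oxy]-2-methylphenoxy}-2-methylbutan-2-yl acetate | Cc1cc(O[Si](Oc2cccc(O[Si](C)(C)C(C)(C)C)c2-c2ccco2)(C(C)C)C(C)C)c(Cl)cc1OCCC(C)(C)OC(C)=O | intermediate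
13 | dilithio derivative of 12: lithium on the ring carbon between chlorine and the alkoxy group, acetate as lithium enolate (not isolated) | Cc1cc(O[Si](Oc2cccc(O[Si](C)(C)C(C)(C)C)c2-c2ccco2)(C(C)C)C(C)C)c(Cl)c([Li])c1OCCC(C)(C)OC(=C)O[Li] | intermediate
14 | aryne from 13 by loss of LiCl: triple bond between the former C–Cl and C–Li carbons, acetate still as lithium enolate (not isolated) | CC1=C(OCCC(C)(C)OC(=C)O[Li])C#CC(O[Si](Oc2cccc(O[Si](C)(C)C(C)(C)C)c2-c2ccco2)(C(C)C)C(C)C)=C1 | intermediate
15 | racemic 4-({1-aryl-6-methyl-1,4-dihydro-1,4-epoxynaphthalen-5-yl}oxy)-2-methylbutan-2-yl acetate in which O-8 of the naphthalene and one ortho-oxygen of the 1-aryl group are bridged by Si(i-Pr)2 (eight-membered dioxasilocine) and the other ortho-oxygen is a tert-butyldimethylsilyl ether | C1=CC2OC1(c1c(O[Si]3(C(C)C)C(C)C)cccc1O[Si](C)(C)C(C)(C)C)c1c(O3)cc(C)c(OCCC(C)(C)OC(C)=O)c12 | intermediate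
16 | the enantiomer of 15 whose two bridgeheads have the configuration of the target | C1=C[C@H]2O[C@]1(c1c(O[Si]3(C(C)C)C(C)C)cccc1O[Si](C)(C)C(C)(C)C)c1c(O3)cc(C)c(OCCC(C)(C)OC(C)=O)c12 | intermediate
17 | 3,5-dihydroxybenzyl alcohol | OCc1cc(O)cc(O)c1 | starting material
18 | 1,3-bis(methoxymethoxy)-5-[(methoxymethoxy)methyl]benzene | COCOCc1cc(OCOC)cc(OCOC)c1 | intermediate
19 | [2,6-bis(methoxymethoxy)-4-[(methoxymethoxy)methyl]phenyl]lithium (not isolated) | [Li]c1c(OCOC)cc(COCOC)cc1OCOC | intermediate
20 | 1-[2,6-bis(methoxymethoxy)-4-[(methoxymethoxy)methyl]phenyl]ethan-1-one (not isolated) | CC(=O)c1c(OCOC)cc(COCOC)cc1OCOC | intermediate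
21 | 1-[2-hydroxy-6-(methoxymethoxy)-4-[(methoxymethoxy)methyl]phenyl]ethan-1-one | CC(=O)c1c(O)cc(COCOC)cc1OCOC | intermediate
22 | (2E)-3-(dimethylamino)-1-[2-hydroxy-6-(methoxymethoxy)-4-[(methoxymethoxy)methyl]phenyl]prop-2-en-1-one | CN(C)/C=C/C(=O)c1c(O)cc(COCOC)cc1OCOC | intermediate
23 | methyl 2-[5-(methoxymethoxy)-7-[(methoxymethoxy)methyl]-4-oxo-4H-chromen-3-yl]-2-oxoacetate | COC(=O)C(=O)c1coc2cc(COCOC)cc(OCOC)c2c1=O | intermediate
24 | methyl 2-[5-hydroxy-7-(hydroxymethyl)-4-oxo-4H-chromen-3-yl]-2-oxoacetate | COC(=O)C(=O)c1coc2cc(CO)cc(O)c2c1=O | intermediate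
25 | bis-silyl ether of aspergichromone B: Si(i-Pr)2 bridging the ring E phenol oxygen and one ring F oxygen, other ring F oxygen as tert-butyldimethylsilyl ether; ring C exo-fused, C1–OH on the bridge side, configuration as in 26 | COC(=O)[C@@]1(O)c2c(oc3cc(CO)cc(O)c3c2=O)[C@H]2[C@@H]1[C@H]1O[C@]2(c2c(O[Si]3(C(C)C)C(C)C)cccc2O[Si](C)(C)C(C)(C)C)c2c(O3)cc(C)c(OCCC(C)(C)OC(C)=O)c21 | intermediate
26 | aspergichromone B (cyclopentane exo-fused to the 1,4-epoxide; C1–OH on the bridge side) | COC(=O)[C@@]1(O)c2c(oc3cc(CO)cc(O)c3c2=O)[C@H]2[C@@H]1[C@H]1O[C@]2(c2c(O)cccc2O)c2c(O)cc(C)c(OCCC(C)(C)OC(C)=O)c21 | target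

Total step count: 15. Longest linear sequence: 9 (steps 1, 2, 3, 5, 6, 7, 8, 14, 15).

Steps most likely to fail
1. Step 14 (Proposed new method). What may go wrong: no rhodation of the chromone C2–H, insertion in the other orientation, or opening of the oxygen bridge by β-oxygen elimination from the alkylrhodium. The fallback would set out from 24 and 16 and come back at 25. Zincation of 24 at C2 with TMPZnCl·LiCl (3.2 equiv, both hydroxyls carried as zinc alkoxides) and quenching with iodine would give methyl 2-[5-hydroxy-7-(hydroxymethyl)-2-iodo-4-oxo-4H-chromen-3-yl]-2-oxoacetate F1. The reductive [3+2] carbocyclisation of ortho-iodoaryl ketones, known with alkynes and with activated or strained alkenes (CoI2(dppe), Zn, MeCN, 80 °C), applied to F1 and 16 would then form the same two bonds from a C–I bond instead of a C–H bond.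
2. Step 7. What may go wrong: attack of the amide base on silicon or on the acetate, or oligomerisation if the eight-membered tethered transition state is too strained. The fallback would give up the tether, set out from 5 and 8, and come back at 15. Silylation of the phenol of 5 would give 4-{4-[(tert-butyldimethylsilyl)oxy]-5-chloro-2-methylphenoxy}-2-methylbutan-2-ol F2, and acetylation would give 4-{4-[(tert-butyldimethylsilyl)oxy]-5-chloro-2-methylphenoxy}-2-methylbutan-2-yl acetate F3. Double silylation of 8 would give 2-[2,6-bis(tert-butyldimethylsilyloxy)phenyl]furan F4. The aryne from F3 (LiN(i-Pr)2) would be trapped intermolecularly by F4 (3 equiv), and the wanted orientation separated as the racemic tris-silyl cycloadduct F5. Buffered fluoride would free the racemic triol F6; i-Pr2SiCl2 would bridge the two neighbouring phenols to the racemic silylene-bridged monophenol F7, and t-BuMe2SiCl would cap the last phenol.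
3. Step 15. What may go wrong: opening of the bridging ether through an ortho-phenoxide (quinone methide pathway) under basic fluoride, or partial loss of the tertiary acetate. The fallback would unmask before the annulation, set out from 16 and come back at 26. Et3N·3HF on 16 would give the enantiopure triol 4-{[1-(2,6-dihydroxyphenyl)-8-hydroxy-6-methyl-1,4-dihydro-1,4-epoxynaphthalen-5-yl]oxy}-2-methylbutan-2-yl acetate F8, and F8 with 24 under the conditions of step 14 would give 26 directly, so that the ring-C annulation is the last step.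

Further compounds
F1 | step 14 | methyl 2-[5-hydroxy-7-(hydroxymethyl)-2-iodo-4-oxo-4H-chromen-3-yl]-2-oxoacetate | COC(=O)C(=O)c1c(I)oc2cc(CO)cc(O)c2c1=O
F2 | step 7 | 4-{4-[(tert-butyldimethylsilyl)oxy]-5-chloro-2-methylphenoxy}-2-methylbutan-2-ol | Cc1cc(O[Si](C)(C)C(C)(C)C)c(Cl)cc1OCCC(C)(C)O
F3 | step 7 | 4-{4-[(tert-butyldimethylsilyl)oxy]-5-chloro-2-methylphenoxy}-2-methylbutan-2-yl acetate | Cc1cc(O[Si](C)(C)C(C)(C)C)c(Cl)cc1OCCC(C)(C)OC(C)=O
F4 | step 7 | 2-[2,6-bis(tert-butyldimethylsilyloxy)phenyl]furan | CC(C)(C)[Si](C)(C)Oc1cccc(O[Si](C)(C)C(C)(C)C)c1-c1ccco1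
F5 | step 7 | racemic 4-({1-[2,6-bis(tert-butyldimethylsilyloxy)phenyl]-8-(tert-butyldimethylsilyloxy)-6-methyl-1,4-dihydro-1,4-epoxynaphthalen-5-yl}oxy)-2-methylbutan-2-yl acetate | C1=CC2OC1(c1c(O[Si](C)(C)C(C)(C)C)cccc1O[Si](C)(C)C(C)(C)C)c1c(O[Si](C)(C)C(C)(C)C)cc(C)c(OCCC(C)(C)OC(C)=O)c12
F6 | step 7 | racemic 4-{[1-(2,6-dihydroxyphenyl)-8-hydroxy-6-methyl-1,4-dihydro-1,4-epoxynaphthalen-5-yl]oxy}-2-methylbutan-2-yl acetate | C1=CC2OC1(c1c(O)cccc1O)c1c(O)cc(C)c(OCCC(C)(C)OC(C)=O)c12
F7 | step 7 | racemic silylene-bridged monophenol (15 without its tert-butyldimethylsilyl group) | C1=CC2OC1(c1c(O[Si]3(C(C)C)C(C)C)cccc1O)c1c(O3)cc(C)c(OCCC(C)(C)OC(C)=O)c12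
F8 | step 15 | 4-{[1-(2,6-dihydroxyphenyl)-8-hydroxy-6-methyl-1,4-dihydro-1,4-epoxynaphthalen-5-yl]oxy}-2-methylbutan-2-yl acetate, enantiomer with the bridgehead configuration of 26 | C1=C[C@H]2O[C@]1(c1c(O)cccc1O)c1c(O)cc(C)c(OCCC(C)(C)OC(C)=O)c12
A1 | direct plan | methyl 2-[2-ethenyl-5-(methoxymethoxy)-7-[(methoxymethoxy)methyl]-4-oxo-4H-chromen-3-yl]-2-oxoacetate | COC(=O)C(=O)c1c(C=C)oc2cc(COCOC)cc(OCOC)c2c1=O
A2 | direct plan | methyl (1S)-1-hydroxy-8-(methoxymethoxy)-6-[(methoxymethoxy)methyl]-9-oxo-1,9-dihydrocyclopenta[b]chromene-1-carboxylate | COC(=O)[C@@]1(O)c2c(oc3cc(COCOC)cc(OCOC)c3c2=O)C=C1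
A3 | direct plan | 4-({1-[2,6-bis(methoxymethoxy)phenyl]-7-(methoxymethoxy)-5-methyl-2-benzofuran-4-yl}oxy)-2-methylbutan-2-yl acetate | O1C(c2c(OCOC)cccc2OCOC)=C2C(OCOC)=CC(C)=C(OCCC(C)(C)OC(C)=O)C2=C1
A4 | direct plan | penta-MOM ether of aspergichromone B | COC(=O)[C@@]1(O)c2c(oc3cc(COCOC)cc(OCOC)c3c2=O)[C@H]2[C@@H]1[C@H]1O[C@]2(c2c(OCOC)cccc2OCOC)c2c(OCOC)cc(C)c(OCCC(C)(C)OC(C)=O)c21
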